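Amounts first: you charge 0.20 M of starting material, and the earlier runs show it in two products, so you can watch what is left outside them.

| flask | starting material | first nucleophile | second nucleophile | protic impurity | remark | time |
|---|---|---|---|---|---|---|
| zeta | 0.20 M | 0.60 M | 0.50 M | 0.10 M | run made earlier |  |
| beta | 0.20 M | 0.60 M | 0.50 M | 0.14 M | run made earlier |  |
| delta | 0.20 M | 0.60 M | 0.50 M | 0.22 M | run made earlier |  |
| north-east | 0.20 M | 0.600 M | 0.500 M | 0.100 M | everything together at the start | 2.5 h |
| north-west | 0.20 M | 0.600 M | 0.500 M (fed, over 1.5 h) | 0.100 M | all else is in the flask from the start; the feed brings no volume worth counting | 2.5 h |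
| north | 0.20 M (fed, over 1.5 h) | 0.600 M | 0.500 M | 0.100 M | all else is in the flask from the start; the feed brings no volume worth counting | 2.5 h |

| run | time / h | solvolysis product / % | target / % |
|---|---|---|---|
| zeta | 0.200 | 5.5 | 8.3 |
| zeta | 0.417 | 7.7 | 13.3 |
| zeta | 0.667 | 10.6 | 18.5 |
| zeta | 1.33 | 18.2 | 29.9 |
| zeta | 2.50 | 22.9 | 41.5 |
| beta | 0.200 | 4.1 | 7.7 |
| beta | 0.667 | 12.1 | 20.0 |
| beta | 1.33 | 17.7 | 31.3 |
| beta | 2.00 | 22.4 | 37.9 |
| beta | 2.50 | 23.2 | 41.3 |
| delta | 0.500 | 9.2 | 15.1 |
| delta | 1.00 | 16.8 | 26.7 |
| delta | 1.50 | 18.0 | 31.8 |
| delta | 2.00 | 21.9 | 38.9 |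
| delta | 2.50 | 25.9 | 42.4 |

(standard deviation of a reading: 1 percentage point)

* the flask that comes out highest in amount of solvolysis product, in percent of the starting material charged, or "all alike" when all lie within 1.5 percentage points (north-east / north-west / north / all alike)
* solvolysis product at the end, in percent of the starting material charged, north-east
* solvolysis product at the end, in percent of the starting material charged, north-west
* solvolysis product at the end, in percent of the starting material charged, north

- the numbers in the tables scatter with a standard deviation of 1 percentage point

In the zeta run, which north-east repeats, the part of the charge in neither product falls to 70.9% at 0.667 h, 51.9% at 1.33 h and 35.6% at 2.50 h. Over its first 0.200 h the zeta run gains solvolysis product at 0.275 h⁻¹ of the charge, as a reading. From 1.33 h or 1.50 h up to 2.50 h the three runs climb on average at 0.0554 h⁻¹, a lower slope, and with a scatter of 1 point in each reading I place no knee between them.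

Pooled at 2.50 h, the runs give 0.575 of solvolysis product per unit of target, the split, or selectivity factor. Impurity from 0.10 M to 0.22 M leaves it at 0.552 and 0.611, as readings. If a whole charge ended in these two products, the curve would level at 36.5%. My own rule, with first nucleophile at 0.600 M: solvolysis product equals the split times the target.

The forecast names north-west, with 24% for north-east, 37% for north-west and 20% for north. It lets the ratio rise where second nucleophile is scarce, and adds: “this dependence is inferred, not shown, and the north-west estimate is the least secure”.

The flasks give north-west as highest, with 23.9%, 26.7% and 20.1% in that order.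

    intermediate → side product (k = 2.30 × 10⁻⁴ s⁻¹)
    intermediate → solvolysis product (k = 0.210 s⁻¹)
    second nucleophile + protic impurity → quenched reagent (k = 0.00260 M⁻¹ s⁻¹)
    starting material → intermediate (k = 3.30 × 10⁻⁴ s⁻¹)
    starting material ⇌ dormant form (K = 0.810, k = 8.30 × 10⁻⁴ s⁻¹)
    second nucleophile + intermediate → other capture product (k = 0.330 M⁻¹ s⁻¹)
    first nucleophile + intermediate → target (k = 0.640 M⁻¹ s⁻¹)

North-west holds 45.0% of target, and the split turns that into 25.9%, beside 26.7% computed. In north, intermediate goes to target 1.7 times as fast as to solvolysis product at 1.36 h, and 1.6 times at 2.50 h; in the scheme, intermediate cancels from that ratio, leaving first nucleophile in it and no second nucleophile.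

So take the neighbour of north with 0.24 M of first nucleophile: the split, scaled by 2.50, becomes 1.44, and its target of 19.8% then gives 28.4%. The computed flask holds 29.5%.

Readings and results are simulated from invented constants; noise was put on by code.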